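**Plan**

- Enabling feature: in the ten-membered ring C2 and C7 are 1,6 to each other. A C2–C7 bond turns the ring into a decalin (ring A: C7–C8–C9–C10=C1–C2, holding the cis C1=C10 alkene; ring B: C2–C3–C4–C5–C6–C7) in which the C2 oxygen and the C6 carbonyl are in an aldol relationship across C2–C7, and C11, next to C7, can hold the C13 oxygen as an epoxide.
- Retrosynthesis: cut the C8 tiglate and the C2 and C13 acetates, open the O6–C12 enol lactone, then add back C2–C7 and the C11–C13 epoxide (reverse of a retro-aldol/epoxide-opening fragmentation). The decalin is cut at C8–C9 and C2–C7 (Diels–Alder), C7–C11 (oxalate Claisen), C7=C8 (orthoformate), C6–C7 and C1–C2 (organometallic additions), leaving 3-hydroxy-3-methylglutaric acid (C2–C6, C15).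
- Forward: the chain grows from the glutarate, C2 arm first (through a temporary δ-lactone), then the C6 arm. Rings A and B close together in one intramolecular Diels–Alder reaction, the fragmentation reveals the ten-membered ring, and the butenolide closes afterwards.
- Stereochemistry: C4 from enzymatic desymmetrisation; C8 from the catalyst-controlled cycloaddition; C2 from C4-hydroxyl-directed syn reduction; C1=C10 (Z) from the cyclohexene; C7=C11 and C5=C6 from the lactone and the medium ring; the tiglate alkene from the reagent.

Key step: step 16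

Numbering: germacrane numbering is used for every intermediate (ring C1–C10; C11–C13 the three-carbon unit on C7; C14 on C10; C15 on C4).
Assumption: the (S,S)-ligand of step 14 is taken to deliver (8R); if the copper complex selects the other dienophile face, its enantiomer is used instead.
Remark: the C2 carbinol of 8–18, the C7=C8 geometry of 16–20 and the C2, C7 and C11 centres of 21, 23 and 24 are drawn in one form only; all of them disappear by step 16, so their isomers converge.

**Route**

Step 1
Reactants: 1 3-hydroxy-3-methylglutaric acid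
Product: 2 dimethyl 3-hydroxy-3-methylglutarate
Conditions: MeI, K2CO3, DMF, rt
Reagents that add atoms: iodomethane, CI
Why: Carboxylate O-alkylation (SN2) esterifies both acids without acid, so the tertiary β-hydroxyl is neither alkylated nor eliminated.

Step 2
Reactants: 2 dimethyl 3-hydroxy-3-methylglutarate
Product: 3 (S)-3-hydroxy-5-methoxy-3-methyl-5-oxopentanoic acid
Conditions: pig liver esterase, pH 7 phosphate buffer, 1 M NaOH (pH-stat), rt; then HCl to pH 2
Reagents that add atoms: water, O
Why: Enzymatic desymmetrisation of a prochiral diester: the esterase should hydrolyse one enantiotopic ester group and stop at the half ester, which sets C4 as (S) with the free acid on the future C3–C2 arm.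

Step 3
Reactants: 3 (S)-half ester
Product: 4 methyl (S)-3-hydroxy-5-[methoxy(methyl)amino]-3-methyl-5-oxopentanoate
Conditions: MeNH(OMe)·HCl, EDC·HCl, HOBt (cat.), N-methylmorpholine, CH2Cl2, 0 °C → rt
Reagents that add atoms: N,O-dimethylhydroxylamine hydrochloride, CNOC.Cl
Why: Carbodiimide amide coupling converts only the free acid into the Weinreb amide, which differentiates the two arms, while the tertiary alcohol is too hindered to be acylated.

Step 4
Reactants: 4 Weinreb amide
Product: 5 methyl (S)-3-(tert-butyldimethylsilyloxy)-5-[methoxy(methyl)amino]-3-methyl-5-oxopentanoate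
Conditions: t-BuMe2SiOTf, 2,6-lutidine, CH2Cl2, 0 °C → rt
Reagents that add atoms: tert-butyldimethylsilyl triflate, CC(C)(C)[Si](C)(C)OS(=O)(=O)C(F)(F)F
Why: Silyl triflate silylation protects the tertiary C4 hydroxyl against retro-aldol cleavage and elimination, and this silyl group is chosen because it must outlast a secondary silyl ether in step 11 and the trimethylsilyl ether in step 16.

Step 5
Reactants: 5 silylated Weinreb amide
Product: 6 methyl (S)-3-(tert-butyldimethylsilyloxy)-3-methyl-5-oxopentanoate
Conditions: Cp2Zr(H)Cl, THF, rt; aqueous work-up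
Reagents that add atoms: none
Why: Hydrozirconation of the amide carbonyl gives a zirconium hemiaminal that releases the C2 aldehyde on work-up, an amide-selective reduction that leaves the methyl ester untouched.

Step 6
Reactants: 6 C2 aldehyde; 7 2-methylallylmagnesium chloride
Product: 9 (4S)-4-(tert-butyldimethylsilyloxy)-4-methyl-6-(2-methylallyl)oxan-2-one (both epimers at the new carbinol carbon), via hydroxy ester 8 (not isolated)
Conditions: THF, –78 °C, AcOH quench; then camphorsulfonic acid (cat.), CH2Cl2, rt
Reagents that add atoms: none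
Why: Grignard addition to the aldehyde (faster than to the ester at –78 °C) brings in C1, C9, C10 and C14, and acid-catalysed lactonisation of the δ-hydroxy ester (helped by the gem-disubstituted C4) masks the new C2 hydroxyl and makes C6 an acyl donor; C2 forms as both epimers, which does not matter because it is oxidised in step 12.

Step 7
Reactants: 9 δ-lactone; 10 methyllithium
Product: 11 (4S)-4-(tert-butyldimethylsilyloxy)-6-hydroxy-4,8-dimethylnon-8-en-2-one
Conditions: THF, –78 °C; AcOH quench at –78 °C
Reagents that add atoms: none
Why: Single addition of an organolithium to a δ-lactone: the lithium lactolate is stable at low temperature and collapses only on work-up, so the methyl ketone (C7) should form without over-addition.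

Step 8
Reactants: 11 hydroxy ketone
Product: 12 (4S)-4,6-bis(tert-butyldimethylsilyloxy)-4,8-dimethylnon-8-en-2-one
Conditions: t-BuMe2SiCl, imidazole, DMF, rt
Reagents that add atoms: tert-butyldimethylsilyl chloride, CC(C)(C)[Si](C)(C)Cl
Why: Silylation of the secondary alcohol of the open hydroxy ketone tautomer (the lactol hydroxyl is tertiary and unreactive) fixes the open chain and protects C2–OH for the Claisen condensation.

Step 9
Reactants: 12 methyl ketone; 13 diallyl oxalate
Product: 14 allyl (6S)-6,8-bis(tert-butyldimethylsilyloxy)-6,10-dimethyl-2,4-dioxoundec-10-enoate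
Conditions: LiN(SiMe3)2, THF, –78 °C; then 13, –78 → –20 °C; dilute HCl work-up
Reagents that add atoms: none
Why: Crossed Claisen condensation: kinetic deprotonation occurs at the unhindered methyl group (C7) and not at the neopentylic C5 methylene, and the oxalate has no α-hydrogen and is highly electrophilic, so one C-acylation product should form and is protected as its enolate until work-up.

Step 10
Reactants: 14 2,4-dioxo ester; 15 trimethyl orthoformate
Product: 17 allyl (6S)-6,8-bis(tert-butyldimethylsilyloxy)-3-[(4-methoxybenzyloxy)methylene]-6,10-dimethyl-2,4-dioxoundec-10-enoate, via methoxymethylene compound 16 (not isolated)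
Conditions: 15, Ac2O, 80 °C; evaporate; then 4-methoxybenzyl alcohol, pyridinium p-toluenesulfonate (cat.), toluene, 45 °C, reduced pressure
Reagents that add atoms: 4-methoxybenzyl alcohol, COc1ccc(CO)cc1
Why: Orthoformate condensation at the doubly activated C7 methylene gives the methoxymethylene tricarbonyl (C8), and acid-catalysed addition–elimination (vinylogous transesterification) exchanges methanol for 4-methoxybenzyl alcohol as methanol is removed; the push–pull alkene geometry is labile and irrelevant.

Step 11
Reactants: 17 bis-silyl ether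
Product: 18 allyl (6S)-6-(tert-butyldimethylsilyloxy)-8-hydroxy-3-[(4-methoxybenzyloxy)methylene]-6,10-dimethyl-2,4-dioxoundec-10-enoate
Conditions: HF·pyridine, pyridine, THF, 0 °C → rt
Reagents that add atoms: none
Why: Fluoride-mediated desilylation should distinguish the secondary C2 silyl ether from the much more hindered tertiary C4 silyl ether.

Step 12
Reactants: 18 C2 alcohol
Product: 19 allyl (6S)-6-(tert-butyldimethylsilyloxy)-3-[(4-methoxybenzyloxy)methylene]-6,10-dimethyl-2,4,8-trioxoundec-10-enoate
Conditions: Dess–Martin periodinane, NaHCO3, CH2Cl2, 0 °C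
Reagents that add atoms: none
Why: Dess–Martin oxidation under buffered neutral conditions gives the β,γ-unsaturated C2 ketone without moving the 1,1-disubstituted alkene into conjugation and without touching the enol ether or the keto ester.

Step 13
Reactants: 19 β,γ-unsaturated ketone
Product: 20 allyl (6S,8Z)-6-(tert-butyldimethylsilyloxy)-3-[(4-methoxybenzyloxy)methylene]-6,10-dimethyl-2,4-dioxo-8-(trimethylsilyloxy)undeca-8,10-dienoate
Conditions: Me3SiOTf, Et3N, CH2Cl2, –78 °C; cold NaHCO3 work-up, used crude
Reagents that add atoms: trimethylsilyl triflate, C[Si](C)(C)OS(=O)(=O)C(F)(F)F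
Why: Soft enolisation: the C1 methylene, activated by both the C2 carbonyl and the C9=C10 alkene, is by far the most acidic position, so silylation should give the conjugated 1-silyloxy diene C9=C10–C1=C2 regioselectively with the usual Z enol ether geometry (tether outside).

Step 14
Reactants: 20 silyloxy triene
Product: 21 Diels–Alder adduct (trans-fused decalin with 2-OSiMe3, 4-OSiMe2t-Bu, 6-oxo, 7-C(=O)CO2allyl, 8-OPMB)
Conditions: Cu(OTf)2 (10 mol %), 2,2'-isopropylidenebis[(4S)-4-tert-butyl-2-oxazoline] (11 mol %), 4 Å molecular sieves, CH2Cl2, –40 → 0 °C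
Reagents that add atoms: none
Why: Catalytic asymmetric intramolecular Diels–Alder reaction: the copper bis(oxazoline) Lewis acid chelates the 1,3-dicarbonyl unit of the dienophile, the four-atom tether C3–C6 lets C8–C9 and C2–C7 form together (rings A and B), and the ligand screens one face of C7=C8, which sets C8 (R) independently of C4; C2 and C7 (drawn for the keto-ester-endo, trans-fused adduct) are sacrificial.

Step 15
Reactants: 21 Diels–Alder adduct; 22 trimethylsulfonium iodide
Product: 23 epoxy decalin (C7 bears the 2-(allyloxycarbonyl)oxiran-2-yl group, C11–C13 epoxide)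
Conditions: 22, KN(SiMe3)2, THF, –10 °C; then 21, –78 → –20 °C
Reagents that add atoms: none
Why: Corey–Chaykovsky epoxidation: the sulfonium ylide adds to the most electrophilic carbonyl, the ketone of the α-keto ester, not to the neopentylic C6 ketone, and the betaine closes to the glycidic ester; either C11 epimer serves.

Step 16
Reactants: 23 epoxy decalin
Product: 25 (4S,8R)-ten-membered 2,6-dione bearing the C7=C11 allyl ester syn to C6 plus the free C13 alcohol, via decalinol 24 (not isolated)
Conditions: K2CO3 (0.5 equiv), MeOH, –10 → 0 °C; pH 7 buffer quench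
Reagents that add atoms: none
Why: Methanolysis of the trimethylsilyl ether (the tertiary tert-butyldimethylsilyl ether at C4 is inert) gives the C2 alkoxide of 24, whose only β-carbonyl partner is C6, so retro-aldol cleavage breaks the C2–C7 bond shared by rings A and B and leaves the C2 enone and a C6 enolate in a ten-membered ring; the enolate then expels the epoxide oxygen from C11 (E1cB), creating C7=C11 and the C13 alkoxide. The closest known reaction type is the Grob-type fragmentation of a bicyclic β-hydroxy ketone in which retro-aldol cleavage is coupled to a β-elimination that opens an epoxide. No ring is closed: the ten-membered ring appears by cutting the fusion bond of the decalin, so no medium-ring cyclisation is needed, and C1=C10 is Z because it was a cyclohexene alkene. No stereocentre is formed; C2, C7 and C11 become trigonal, which is why their configurations in 23 do not matter, and C4 and C8 are untouched. The step needs elimination towards C11 and not towards C8, and it must be irreversible: epoxide strain makes the C11 oxygen a far better leaving group than the benzylic ether oxygen on C8, and strain release plus two newly conjugated carbonyl groups prevent re-closure. The C7=C11 geometry is decided in the elimination and is not enforced by the substrate; the isomer with C12 syn to C6 is the one wanted, because only it can lactonise in step 18.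

Step 17
Reactants: 25 allyl ester
Product: 26 keto acid (C12 acid syn to C6, free C13 alcohol; in equilibrium with its hydroxybutenolide ring tautomer)
Conditions: Pd(PPh3)4 (5 mol %), morpholine, THF, rt; dilute HCl work-up
Reagents that add atoms: none
Why: Palladium-catalysed allyl transfer (π-allyl complex) to morpholine frees the C12 acid under neutral conditions, and it is done before C13 is acetylated because an allylic acetate on an acrylate would itself ionise with zerovalent palladium.

Step 18
Reactants: 26 keto acid
Product: 27 6,12-enol lactone with C13 acetate (2-oxo, 4-OSiMe2t-Bu, 8-OPMB)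
Conditions: Ac2O, NaOAc, 60 °C
Reagents that add atoms: acetic anhydride, CC(=O)OC(C)=O
Why: Dehydrative enol lactonisation: the cis-keto acid, activated by the anhydride, is O-acylated by the C5 enol of the C6 ketone to give the γ-ylidene butenolide with the in-ring cis C5=C6 alkene that the ten-membered ring accommodates, and the primary C13 alcohol is acetylated in the same operation.

Step 19
Reactants: 27 silyl ether
Product: 28 C4 tertiary alcohol (2-oxo, 8-OPMB, 13-OAc, 6,12-olide)
Conditions: HF·pyridine, THF, rt
Reagents that add atoms: none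
Why: Acidic fluoride cleaves the tertiary silyl ether without forming a C4 alkoxide, which would undergo retro-aldol cleavage next to the C2 ketone.

Step 20
Reactants: 28 β-hydroxy enone
Product: 29 (2R,4S)-2,4-diol (8-OPMB, 13-OAc, 6,12-olide)
Conditions: Et2BOMe, THF/MeOH, –78 °C; NaBH4; AcOH quench, MeOH co-evaporation
Reagents that add atoms: none
Why: Narasaka–Prasad reduction: the boron chelate between the C4 hydroxyl and the C2 carbonyl directs external hydride to give the 1,3-syn diol, that is (2R), and the activated ketone is reduced at –78 °C before the lactone or the acetate can react.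

Step 21
Reactants: 29 diol
Product: 30 C2 acetate (free C4–OH, 8-OPMB, 13-OAc, 6,12-olide)
Conditions: Ac2O, pyridine, 4-(dimethylamino)pyridine (cat.), CH2Cl2, 0 °C
Reagents that add atoms: acetic anhydride, CC(=O)OC(C)=O
Why: Nucleophile-catalysed acylation esterifies the secondary allylic alcohol, while the tertiary C4 alcohol does not react under these conditions.

Step 22
Reactants: 30 4-methoxybenzyl ether
Product: 31 C8 alcohol (2-OAc, 13-OAc, free C4–OH, 6,12-olide)
Conditions: DDQ, CH2Cl2/pH 7 buffer, 0 °C
Reagents that add atoms: none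
Why: Oxidative cleavage of the 4-methoxybenzyl ether through its benzylic oxocarbenium ion, hydrolysed by the buffer, should leave the esters, the alkenes and the tertiary alcohol untouched.

Step 23
Reactants: 31 C8 alcohol; 32 tigloyl chloride
Product: 33 CNP0166369.1
Conditions: pyridine, 4-(dimethylamino)pyridine (cat.), CH2Cl2, 0 °C → rt
Reagents that add atoms: none
Why: Acyl chloride esterification with nucleophilic catalysis acylates the only secondary alcohol with retention at C8, and the E geometry of the tiglate comes from the reagent.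

**Compound list**

1 | 3-hydroxy-3-methylglutaric acid | CC(O)(CC(=O)O)CC(=O)O | starting material
2 | dimethyl 3-hydroxy-3-methylglutarate | COC(=O)CC(C)(O)CC(=O)OC | intermediate
3 | (S)-3-hydroxy-5-methoxy-3-methyl-5-oxopentanoic acid (acid arm = C3–C2, ester arm = C5–C6) | OC(=O)C[C@](C)(O)CC(=O)OC | intermediate
4 | methyl (S)-3-hydroxy-5-[methoxy(methyl)amino]-3-methyl-5-oxopentanoate | CON(C)C(=O)C[C@](C)(O)CC(=O)OC | intermediate
5 | methyl (S)-3-(tert-butyldimethylsilyloxy)-5-[methoxy(methyl)amino]-3-methyl-5-oxopentanoate | CON(C)C(=O)C[C@](C)(O[Si](C)(C)C(C)(C)C)CC(=O)OC | intermediate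
6 | methyl (S)-3-(tert-butyldimethylsilyloxy)-3-methyl-5-oxopentanoate (C2 aldehyde) | O=CC[C@](C)(O[Si](C)(C)C(C)(C)C)CC(=O)OC | intermediate
7 | 2-methylallylmagnesium chloride | C=C(C)C[Mg]Cl | starting material
8 | methyl (3S)-3-(tert-butyldimethylsilyloxy)-5-hydroxy-3,7-dimethyloct-7-enoate (C2 carbinol, both epimers; not isolated) | C=C(C)CC(O)C[C@](C)(O[Si](C)(C)C(C)(C)C)CC(=O)OC | intermediate
9 | (4S)-4-(tert-butyldimethylsilyloxy)-4-methyl-6-(2-methylallyl)oxan-2-one (lactone O on C2, carbonyl = C6; both C2 epimers) | C=C(C)CC1C[C@](C)(O[Si](C)(C)C(C)(C)C)CC(=O)O1 | intermediate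
10 | methyllithium | [Li]C | starting material
11 | (4S)-4-(tert-butyldimethylsilyloxy)-6-hydroxy-4,8-dimethylnon-8-en-2-one (both C2 epimers; ring-chain tautomer with its lactol) | C=C(C)CC(O)C[C@](C)(O[Si](C)(C)C(C)(C)C)CC(C)=O | intermediate
12 | (4S)-4,6-bis(tert-butyldimethylsilyloxy)-4,8-dimethylnon-8-en-2-one | C=C(C)CC(O[Si](C)(C)C(C)(C)C)C[C@](C)(O[Si](C)(C)C(C)(C)C)CC(C)=O | intermediate
13 | diallyl oxalate | C=CCOC(=O)C(=O)OCC=C | starting material
14 | allyl (6S)-6,8-bis(tert-butyldimethylsilyloxy)-6,10-dimethyl-2,4-dioxoundec-10-enoate (enolised; C7 methylene between C6 and C11) | C=C(C)CC(O[Si](C)(C)C(C)(C)C)C[C@](C)(O[Si](C)(C)C(C)(C)C)CC(=O)CC(=O)C(=O)OCC=C | intermediate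
15 | trimethyl orthoformate | COC(OC)OC | starting material
16 | 3-(methoxymethylene) derivative of 14 (drawn Z, methoxy syn to the keto ester; not isolated) | C=C(C)CC(O[Si](C)(C)C(C)(C)C)C[C@](C)(O[Si](C)(C)C(C)(C)C)CC(=O)/C(=C/OC)C(=O)C(=O)OCC=C | intermediate
17 | allyl (6S)-6,8-bis(tert-butyldimethylsilyloxy)-3-[(4-methoxybenzyloxy)methylene]-6,10-dimethyl-2,4-dioxoundec-10-enoate (drawn Z) | C=C(C)CC(O[Si](C)(C)C(C)(C)C)C[C@](C)(O[Si](C)(C)C(C)(C)C)CC(=O)/C(=C/OCc1ccc(OC)cc1)C(=O)C(=O)OCC=C | intermediate
18 | allyl (6S)-6-(tert-butyldimethylsilyloxy)-8-hydroxy-3-[(4-methoxybenzyloxy)methylene]-6,10-dimethyl-2,4-dioxoundec-10-enoate (both C2 epimers) | C=C(C)CC(O)C[C@](C)(O[Si](C)(C)C(C)(C)C)CC(=O)/C(=C/OCc1ccc(OC)cc1)C(=O)C(=O)OCC=C | intermediate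
19 | allyl (6S)-6-(tert-butyldimethylsilyloxy)-3-[(4-methoxybenzyloxy)methylene]-6,10-dimethyl-2,4,8-trioxoundec-10-enoate (β,γ-unsaturated C2 ketone) | C=C(C)CC(=O)C[C@](C)(O[Si](C)(C)C(C)(C)C)CC(=O)/C(=C/OCc1ccc(OC)cc1)C(=O)C(=O)OCC=C | intermediate
20 | allyl (6S,8Z)-6-(tert-butyldimethylsilyloxy)-3-[(4-methoxybenzyloxy)methylene]-6,10-dimethyl-2,4-dioxo-8-(trimethylsilyloxy)undeca-8,10-dienoate (diene C9=C10–C1=C2–OSiMe3) | C=C(C)/C=C(\O[Si](C)(C)C)C[C@](C)(O[Si](C)(C)C(C)(C)C)CC(=O)/C(=C/OCc1ccc(OC)cc1)C(=O)C(=O)OCC=C | intermediate
21 | Diels–Alder adduct: trans-fused decalin (ring A C7–C8–C9–C10=C1–C2, ring B C2–C3–C4–C5–C6–C7) with 2-OSiMe3, (4S)-4-methyl-4-OSiMe2t-Bu, 6-oxo, 7-C(=O)CO2allyl, (8R)-8-OPMB, 10-methyl; 8-OPMB cis and 2-OSiMe3 trans to the C7 keto ester | COc1ccc(CO[C@@H]2CC(C)=C[C@]3(O[Si](C)(C)C)C[C@](C)(O[Si](C)(C)C(C)(C)C)CC(=O)[C@@]23C(=O)C(=O)OCC=C)cc1 | intermediate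
22 | trimethylsulfonium iodide | C[S+](C)C.[I-] | starting material
23 | epoxy decalin: as 21 but C7 bears the 2-(allyloxycarbonyl)oxiran-2-yl group (C11 epoxide carbon, C13 epoxide methylene, C12 ester) | COc1ccc(CO[C@@H]2CC(C)=C[C@]3(O[Si](C)(C)C)C[C@](C)(O[Si](C)(C)C(C)(C)C)CC(=O)[C@@]23[C@]4(CO4)C(=O)OCC=C)cc1 | intermediate
24 | C2 tertiary alcohol of 23 (reacts on as its alkoxide; not isolated) | COc1ccc(CO[C@@H]2CC(C)=C[C@]3(O)C[C@](C)(O[Si](C)(C)C(C)(C)C)CC(=O)[C@@]23[C@]4(CO4)C(=O)OCC=C)cc1 | intermediate
25 | (4S,8R)-cyclodec-1(10)Z-ene-2,6-dione with 4-methyl-4-OSiMe2t-Bu, 8-OPMB, 10-methyl and the exocyclic C7=C11 alkene bearing CO2allyl (syn to C6) and CH2OH | COc1ccc(CO[C@@H]2C/C(C)=C\C(=O)C[C@](C)(O[Si](C)(C)C(C)(C)C)CC(=O)/C2=C(/CO)C(=O)OCC=C)cc1 | intermediate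
26 | C12 carboxylic acid of 25 (acid syn to C6; free C13 alcohol) | COc1ccc(CO[C@@H]2C/C(C)=C\C(=O)C[C@](C)(O[Si](C)(C)C(C)(C)C)CC(=O)/C2=C(/CO)C(=O)O)cc1 | intermediate
27 | (4S,8R)-6,12-enol lactone (C5=C6 with C4 and C7 cis; C7=C11 butenolide) with 2-oxo, 4-OSiMe2t-Bu, 8-OPMB, 13-OAc | COc1ccc(CO[C@@H]2C/C(C)=C\C(=O)C[C@](C)(O[Si](C)(C)C(C)(C)C)/C=C3/OC(=O)C(COC(C)=O)=C32)cc1 | intermediate
28 | (4S,8R)-4-hydroxy-2-oxo lactone (8-OPMB, 13-OAc) | COc1ccc(CO[C@@H]2C/C(C)=C\C(=O)C[C@](C)(O)/C=C3/OC(=O)C(COC(C)=O)=C32)cc1 | intermediate
29 | (2R,4S,8R)-2,4-dihydroxy lactone (8-OPMB, 13-OAc) | COc1ccc(CO[C@@H]2C/C(C)=C\[C@H](O)C[C@](C)(O)/C=C3/OC(=O)C(COC(C)=O)=C32)cc1 | intermediate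
30 | (2R,4S,8R)-2-acetoxy-4-hydroxy lactone (8-OPMB, 13-OAc) | COc1ccc(CO[C@@H]2C/C(C)=C\[C@H](OC(C)=O)C[C@](C)(O)/C=C3/OC(=O)C(COC(C)=O)=C32)cc1 | intermediate
31 | (2R,4S,8R)-2,13-diacetoxy-4,8-dihydroxygermacra-1(10)Z,5,7(11)-trien-6,12-olide | O[C@@H]1C/C(C)=C\[C@H](OC(C)=O)C[C@](C)(O)/C=C2/OC(=O)C(COC(C)=O)=C21 | intermediate
32 | tigloyl chloride, (E)-2-methylbut-2-enoyl chloride | C/C=C(\C)C(Cl)=O | starting material
33 | CNP0166369.1: (2R,4S,8R)-2,13-diacetoxy-4-hydroxy-8-tigloyloxygermacra-1(10)Z,5,7(11)-trien-6,12-olide | C/C=C(\C)C(=O)O[C@@H]1C/C(C)=C\[C@H](OC(C)=O)C[C@](C)(O)/C=C2/OC(=O)C(COC(C)=O)=C21 | target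

**Step count**

Total: 23 steps. Longest linear sequence: 23 steps, from 1 (all other starting materials are bought).

**Steps most likely to fail**

Step 14 (cycloaddition). The Lewis-acid pathway may become stepwise: C9 adds to C8 first, and the chelated dicarbonyl enolate then expels the C8 alkoxide or closes through oxygen (oxa-cycloaddition). The inside silyloxy group also slows the concerted reaction, and on a substrate that already carries C4 the ligand may not control the C8 face. The fallback gives up catalyst control and moves the cycloaddition to the uncatalysed, concerted regime. Setting out from 20, the triene would be heated in toluene at 80 °C with a trace of 2,6-di-tert-butyl-4-methylphenol and no Lewis acid. C8 would then form on both dienophile faces, and 21 would be separated by chromatography from the diastereomer with C2, C7 and C8 inverted, adduct F1. The route is rejoined at 21.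

Step 16 (fragmentation). The enolate may open the epoxide through the rotamer that places the hydroxymethyl group, not the ester, on the C6 side. The wrong alkene geometry then forms, and the C13 hydroxyl adds to the C6 ketone (hemiketal, on the way to a furan). The fallback corrects the alkene afterwards instead of relying on kinetic control in the elimination. Setting out from 23, the same fragmentation would then deliver mainly the geometric isomer with C13 syn to C6, dione F2. Irradiation of F2 at 365 nm with thioxanthone in acetonitrile (triplet-sensitised E/Z isomerisation of the tetrasubstituted enone) should give a photostationary mixture. 25 would be taken from it by chromatography and F2 recycled. The route is rejoined at 25.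

Step 20 (reduction). Facial selectivity may be poor or reversed, because the conformation of the ten-membered ring, and not the boron chelate of a tertiary alkoxide, may decide the face of hydride attack. The fallback uses inversion instead of directed delivery. Setting out from 28, reduction with NaBH4 and CeCl3·7H2O in methanol at –78 °C, without chelation, would give the C2 epimer, (2S)-alcohol F3, separated from any 29. A Mitsunobu reaction of F3 with acetic acid (PPh3, diisopropyl azodicarboxylate, toluene, 0 °C) would then install the C2 acetate with inversion. The route is rejoined at 30.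

Further compounds
F1 | step 14 | diastereomer of 21 from addition to the other dienophile face (C2, C7 and C8 inverted, C4 unchanged) | COc1ccc(CO[C@H]2CC(C)=C[C@@]3(O[Si](C)(C)C)C[C@](C)(O[Si](C)(C)C(C)(C)C)CC(=O)[C@]23C(=O)C(=O)OCC=C)cc1
F2 | step 16 | C7=C11 geometric isomer of 25 (CH2OH syn to C6, ester syn to C8) | COc1ccc(CO[C@@H]2C/C(C)=C\C(=O)C[C@](C)(O[Si](C)(C)C(C)(C)C)CC(=O)/C2=C(\CO)C(=O)OCC=C)cc1
F3 | step 20 | C2 epimer of 29, the (2S,4S,8R)-diol | COc1ccc(CO[C@@H]2C/C(C)=C\[C@@H](O)C[C@](C)(O)/C=C3/OC(=O)C(COC(C)=O)=C32)cc1
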